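Ring A is cut first at C1–CO2H, with the side-chain ketone masked as a dioxolane. It is then cut at C3–C4 and C4–C5, which frees C4 as carbon monoxide and leaves an acyclic 3-pivaloyloxy-1,4-enyne. The enyne is cut at C1–C2 (acetylide plus enal) and at O–C5 (phenoxide plus 3-tosyloxyacrolein).
Enabling feature: ring A is a resorcinol with hydroxyls on C2 and C4 (meta), the isocoumarin 8-oxygen on C5 and the 2-oxoheptyl chain on C6. This pattern results when CO enters as C4 between an alkyne terminus (C3) and an aryloxy-bearing alkene terminus (C5) while the ester moves from C1 to C2.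
Forward order: the isocoumarin is made first (benzene ring bought as methyl orsellinate, pyranone ring by enol lactonisation). The C9 keto-ester chain is raised in parallel to a 3-tosyloxy enal, the two are joined through oxygen, the alkyne is added, and ring A closes last around the finished ether.
End game: pivalate removal, carboxylation at C1, ketal hydrolysis.
Stereochemistry: the target has no stereocentre. The only one on the way (the carbinol carbon, future C1) is racemic and becomes sp2, and the enol-ether geometry vanishes on aromatisation.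

Key step: step 14

Assumption: enol-tosylate and enol-ether double bonds are drawn E, the isomer expected to prevail. The Z isomers would follow the same route, because this geometry is erased when ring A becomes aromatic.

Step 1
Reactants: 1 methyl 4-chloro-4-oxobutanoate; 2 pentylmagnesium bromide
Product: 3 methyl 4-oxononanoate
Conditions: Fe(acac)3 (3 mol %), THF, −78 °C
Reagents that add atoms: none
Why: Iron-catalysed Grignard acylation of an acid chloride is far faster than attack on the methyl ester or on the new ketone, so the keto ester should form without over-addition.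

Step 2
Reactants: 3 methyl 4-oxononanoate
Product: 4 methyl 3-(2-pentyl-1,3-dioxolan-2-yl)propanoate
Conditions: HOCH2CH2OH, TsOH·H2O (cat.), PhMe, reflux, Dean–Stark
Reagents that add atoms: ethylene glycol, OCCO
Why: Acid-catalysed ketalisation with azeotropic water removal, routine for γ-keto esters, masks the ketone against the later hydride, Grignard and carboxylation steps.

Step 3
Reactants: 4 methyl 3-(2-pentyl-1,3-dioxolan-2-yl)propanoate
Product: 5 methyl 2-formyl-3-(2-pentyl-1,3-dioxolan-2-yl)propanoate (racemic, in equilibrium with its enol)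
Conditions: NaH, HCO2Me (excess), MeOH (cat.), THF, 0 °C → rt; AcOH quench
Reagents that add atoms: methyl formate, COC=O
Why: The crossed Claisen condensation with non-enolisable formate is driven by the stabilised sodium enolate of the α-formyl ester, the ketal is inert to base, and the new α-centre is configurationally labile and of no consequence.

Step 4
Reactants: 5 methyl 2-formyl-3-(2-pentyl-1,3-dioxolan-2-yl)propanoate
Product: 6 methyl (E)-2-[(2-pentyl-1,3-dioxolan-2-yl)methyl]-3-(tosyloxy)prop-2-enoate
Conditions: TsCl, N-methylimidazole, Et3N, CH2Cl2, 0 °C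
Reagents that add atoms: p-toluenesulfonyl chloride, Cc1ccc(cc1)S(=O)(=O)Cl
Why: O-sulfonylation of the enol of an α-formyl ester by the N-sulfonylimidazolium salt is an established way to β-tosyloxyacrylates, and the amine base should favour the E isomer.

Step 5
Reactants: 6 methyl (E)-2-[(2-pentyl-1,3-dioxolan-2-yl)methyl]-3-(tosyloxy)prop-2-enoate
Product: 7 (E)-3-hydroxy-2-[(2-pentyl-1,3-dioxolan-2-yl)methyl]prop-1-enyl tosylate
Conditions: DIBAL-H (2.5 equiv), CH2Cl2, −78 °C; aq. Rochelle salt
Reagents that add atoms: none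
Why: DIBAL-H reduces conjugated esters in the 1,2-sense to allylic alcohols and leaves enol sulfonates and dioxolanes untouched at low temperature.

Step 6
Reactants: 7 (E)-3-hydroxy-2-[(2-pentyl-1,3-dioxolan-2-yl)methyl]prop-1-enyl tosylate
Product: 8 (E)-2-formyl-3-(2-pentyl-1,3-dioxolan-2-yl)prop-1-enyl tosylate
Conditions: activated MnO2 (excess), CH2Cl2, rt; filtration
Reagents that add atoms: none
Why: Heterogeneous allylic oxidation stops at the enal and needs no aqueous work-up, which suits this water-sensitive vinylogous mixed anhydride.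

Step 7
Reactants: 9 methyl orsellinate
Product: 10 methyl 2,4-dimethoxy-6-methylbenzoate
Conditions: MeI (excess), K2CO3, acetone, reflux
Reagents that add atoms: iodomethane, CI
Why: Williamson O-methylation under forcing conditions alkylates both the free 4-hydroxyl and the chelated 2-hydroxyl, which removes the acidic protons before the carbanion step.

Step 8
Reactants: 11 hexanoyl chloride; 12 N,O-dimethylhydroxylamine hydrochloride
Product: 13 N-methoxy-N-methylhexanamide
Conditions: Et3N (2.2 equiv), CH2Cl2, 0 °C → rt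
Reagents that add atoms: none
Why: Simple N-acylation of the hydroxylamine gives the acyl donor that transfers a single hexanoyl unit to a carbanion.

Step 9
Reactants: 10 methyl 2,4-dimethoxy-6-methylbenzoate; 13 N-methoxy-N-methylhexanamide
Product: 14 methyl 2,4-dimethoxy-6-(2-oxoheptyl)benzoate
Conditions: LDA (1.2 equiv), THF, −78 °C; then 13, −78 → −40 °C; aq. NH4Cl
Reagents that add atoms: none
Why: Lateral lithiation of the ortho-toluate gives a stabilised benzylic carbanion, and its acylation by the N-methoxy-N-methylamide halts at the chelated tetrahedral adduct, so only one acyl transfer should occur.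

Step 10
Reactants: 14 methyl 2,4-dimethoxy-6-(2-oxoheptyl)benzoate
Product: 15 6,8-dimethoxy-3-pentylisocoumarin
Conditions: TsOH·H2O (0.2 equiv), PhMe, reflux, MeOH distilled off
Reagents that add atoms: none
Why: In this acid-catalysed enol lactonisation the oxygen of the aryl-conjugated enol displaces methanol from the neighbouring ester through a six-membered transition state, and acid is preferred because base could divert the keto ester into a naphthalenediol by C-acylation.

Step 11
Reactants: 15 6,8-dimethoxy-3-pentylisocoumarin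
Product: 16 8-hydroxy-6-methoxy-3-pentylisocoumarin
Conditions: BCl3 (1.5 equiv), CH2Cl2, −78 → 0 °C; H2O
Reagents that add atoms: none
Why: In this chelation-directed ether cleavage BCl3 bridges the lactone carbonyl and the peri 8-methoxy oxygen, so only that methyl group is lost and the 6-methoxy group stays.

Step 12
Reactants: 8 (E)-2-formyl-3-(2-pentyl-1,3-dioxolan-2-yl)prop-1-enyl tosylate; 16 8-hydroxy-6-methoxy-3-pentylisocoumarin
Product: 17 (E)-3-[(6-methoxy-1-oxo-3-pentyl-1H-isochromen-8-yl)oxy]-2-[(2-pentyl-1,3-dioxolan-2-yl)methyl]prop-2-enal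
Conditions: K2CO3, DMF (dry), 0 °C → rt
Reagents that add atoms: none
Why: Addition–elimination (vinylogous acyl substitution) of the phenoxide at the β-carbon of the enal expels tosylate, so the O–C5 bond forms at an unhindered sp2 CH and not at a doubly ortho-substituted arene.

Step 13
Reactants: 17 (E)-3-[(6-methoxy-1-oxo-3-pentyl-1H-isochromen-8-yl)oxy]-2-[(2-pentyl-1,3-dioxolan-2-yl)methyl]prop-2-enal; 18 ethynylmagnesium bromide
Product: 20 racemic (E)-1-[(6-methoxy-1-oxo-3-pentyl-1H-isochromen-8-yl)oxy]-2-[(2-pentyl-1,3-dioxolan-2-yl)methyl]pent-1-en-4-yn-3-yl pivalate, via magnesium alkoxide 19 (not isolated)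
Conditions: 18 (1.2 equiv, 0.5 M in THF), THF, −78 → −30 °C; then PivCl, DMAP (cat.), −30 °C → rt; pH 7 buffer
Reagents that add atoms: pivaloyl chloride, CC(C)(C)C(=O)Cl
Why: The 1,2-Grignard addition to the aldehyde at low temperature outruns attack on the donor-deactivated lactone and on the β-carbon, acylating the alkoxide in the same flask avoids isolating the acid-labile 3-aryloxyallylic alcohol, and the new carbinol centre is formed racemic and is lost in step 14.

Step 14
Reactants: 20 racemic (E)-1-[(6-methoxy-1-oxo-3-pentyl-1H-isochromen-8-yl)oxy]-2-[(2-pentyl-1,3-dioxolan-2-yl)methyl]pent-1-en-4-yn-3-yl pivalate; 21 carbon monoxide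
Product: 24 3-hydroxy-4-[(6-methoxy-1-oxo-3-pentyl-1H-isochromen-8-yl)oxy]-5-[(2-pentyl-1,3-dioxolan-2-yl)methyl]phenyl pivalate, via dienylketene 22 (not isolated), via cyclohexadienone 23 (not isolated)
Conditions: [Rh(CO)2Cl]2 (5 mol %), CO (50–80 atm, autoclave), ClCH2CH2Cl, 80 °C
Reagents that add atoms: none
Why: Monovalent rhodium binds the terminal alkyne, the pivalate carbonyl oxygen adds to the internal alkyne carbon (future C2) and the C1–O bond then breaks, so the ester travels by a 1,2-shift and a rhodium vinylcarbene is left on the former alkyne terminus (C3). CO insertion into this carbene makes the C3–C4 bond and releases dienylketene 22; ring A then closes by a thermal six-electron disrotatory electrocyclisation that joins the ketene carbon C4 to the aryloxy-bearing alkene carbon C5, and dienone 23 moves its C5 hydrogen to oxygen and aromatises. The closest known reaction type is this same rhodium-catalysed carbonylative [5+1] benzannulation of 3-acyloxy-1,4-enynes with terminal alkynes to resorcinol monoesters, used here on a member whose alkene terminus carries an aryloxy substituent. No stereocentre survives, since the racemic carbinol carbon becomes sp2 C1 and the sp3 C5 of 23 is lost on enolisation. The step needs a 1,2- and not a 1,3-acyloxy shift, which the unsubstituted alkyne terminus secures, and it needs CO capture ahead of five-membered Rautenstrauch-type closure, which the CO pressure secures. The E enol ether points the bulky aryloxy group outward in the closing triene, and the product carries O–C4 free and O–C2 acylated.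

Step 15
Reactants: 24 3-hydroxy-4-[(6-methoxy-1-oxo-3-pentyl-1H-isochromen-8-yl)oxy]-5-[(2-pentyl-1,3-dioxolan-2-yl)methyl]phenyl pivalate
Product: 25 8-{2,4-dihydroxy-6-[(2-pentyl-1,3-dioxolan-2-yl)methyl]phenoxy}-6-methoxy-3-pentyl-1H-isochromen-1-one
Conditions: K2CO3 (cat.), MeOH–THF, rt
Reagents that add atoms: none
Why: Base-catalysed transesterification of an aryl ester, which has a phenoxide leaving group, should be faster than attack on the lactone carbonyl, which is deactivated by its ortho and para oxygen donors and shielded by the peri aryloxy group.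

Step 16
Reactants: 25 8-{2,4-dihydroxy-6-[(2-pentyl-1,3-dioxolan-2-yl)methyl]phenoxy}-6-methoxy-3-pentyl-1H-isochromen-1-one
Product: 26 2,4-dihydroxy-5-[(6-methoxy-1-oxo-3-pentyl-1H-isochromen-8-yl)oxy]-6-[(2-pentyl-1,3-dioxolan-2-yl)methyl]benzoic acid
Conditions: MeOMgOCO2Me (2 M in DMF, 10 equiv), DMF, 120 °C; brief cold 1 M HCl work-up
Reagents that add atoms: magnesium methyl carbonate, CO[Mg]OC(=O)OC
Why: This is a Kolbe–Schmitt-type carboxylation through the magnesium phenoxide chelate, the method that turns 5-alkylresorcinols into 6-alkyl-β-resorcylic acids, and it should place CO2 on C1 (ortho to O–C2, para to O–C4) while the ketal keeps the side chain from being carboxylated.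

Step 17
Reactants: 26 2,4-dihydroxy-5-[(6-methoxy-1-oxo-3-pentyl-1H-isochromen-8-yl)oxy]-6-[(2-pentyl-1,3-dioxolan-2-yl)methyl]benzoic acid
Product: 27 β-collatolic acid
Conditions: 1 M HCl, THF, rt
Reagents that add atoms: water, O
Why: Mild aqueous acid hydrolysis of a dialkyl ketone dioxolane at room temperature frees the 2-oxoheptyl ketone and is too gentle for decarboxylation of the resorcylic acid or dehydrative lactonisation of ring A.

Compound list
1 | methyl 4-chloro-4-oxobutanoate | COC(=O)CCC(=O)Cl | starting material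
2 | pentylmagnesium bromide | CCCCC[Mg]Br | starting material
3 | methyl 4-oxononanoate | CCCCCC(=O)CCC(=O)OC | intermediate
4 | methyl 3-(2-pentyl-1,3-dioxolan-2-yl)propanoate | CCCCCC1(CCC(=O)OC)OCCO1 | intermediate
5 | methyl 2-formyl-3-(2-pentyl-1,3-dioxolan-2-yl)propanoate (racemic, enolisable) | CCCCCC1(CC(C=O)C(=O)OC)OCCO1 | intermediate
6 | methyl (E)-2-[(2-pentyl-1,3-dioxolan-2-yl)methyl]-3-(tosyloxy)prop-2-enoate | COC(=O)/C(CC1(CCCCC)OCCO1)=C/OS(=O)(=O)c1ccc(C)cc1 | intermediate
7 | (E)-3-hydroxy-2-[(2-pentyl-1,3-dioxolan-2-yl)methyl]prop-1-enyl tosylate | OC/C(CC1(CCCCC)OCCO1)=C/OS(=O)(=O)c1ccc(C)cc1 | intermediate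
8 | (E)-2-formyl-3-(2-pentyl-1,3-dioxolan-2-yl)prop-1-enyl tosylate | O=C/C(CC1(CCCCC)OCCO1)=C/OS(=O)(=O)c1ccc(C)cc1 | intermediate
9 | methyl orsellinate | COC(=O)c1c(C)cc(O)cc1O | starting material
10 | methyl 2,4-dimethoxy-6-methylbenzoate | COC(=O)c1c(C)cc(OC)cc1OC | intermediate
11 | hexanoyl chloride | CCCCCC(=O)Cl | starting material
12 | N,O-dimethylhydroxylamine hydrochloride | CNOC.Cl | starting material
13 | N-methoxy-N-methylhexanamide | CCCCCC(=O)N(C)OC | intermediate
14 | methyl 2,4-dimethoxy-6-(2-oxoheptyl)benzoate | CCCCCC(=O)Cc1cc(OC)cc(OC)c1C(=O)OC | intermediate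
15 | 6,8-dimethoxy-3-pentylisocoumarin | CCCCCc1cc2cc(OC)cc(OC)c2c(=O)o1 | intermediate
16 | 8-hydroxy-6-methoxy-3-pentylisocoumarin | CCCCCc1cc2cc(OC)cc(O)c2c(=O)o1 | intermediate
17 | (E)-3-[(6-methoxy-1-oxo-3-pentyl-1H-isochromen-8-yl)oxy]-2-[(2-pentyl-1,3-dioxolan-2-yl)methyl]prop-2-enal | O=C/C(CC1(CCCCC)OCCO1)=C/Oc1cc(OC)cc2cc(CCCCC)oc(=O)c12 | intermediate
18 | ethynylmagnesium bromide | C#C[Mg]Br | starting material
19 | bromomagnesium alkoxide of the racemic (E)-1-aryloxy-pent-1-en-4-yn-3-ol | C#CC(O[Mg]Br)/C(CC1(CCCCC)OCCO1)=C/Oc1cc(OC)cc2cc(CCCCC)oc(=O)c12 | intermediate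
20 | racemic (E)-1-[(6-methoxy-1-oxo-3-pentyl-1H-isochromen-8-yl)oxy]-2-[(2-pentyl-1,3-dioxolan-2-yl)methyl]pent-1-en-4-yn-3-yl pivalate | C#CC(OC(=O)C(C)(C)C)/C(CC1(CCCCC)OCCO1)=C/Oc1cc(OC)cc2cc(CCCCC)oc(=O)c12 | intermediate
21 | carbon monoxide | [C-]#[O+] | starting material
22 | dienylketene: 6-[(6-methoxy-1-oxo-3-pentyl-1H-isochromen-8-yl)oxy]-5-[(2-pentyl-1,3-dioxolan-2-yl)methyl]-3-(pivaloyloxy)hexa-1,3,5-trien-1-one | O=C=C/C(OC(=O)C(C)(C)C)=C\C(CC1(CCCCC)OCCO1)=C\Oc1cc(OC)cc2cc(CCCCC)oc(=O)c12 | intermediate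
23 | racemic 6-[(6-methoxy-1-oxo-3-pentyl-1H-isochromen-8-yl)oxy]-5-[(2-pentyl-1,3-dioxolan-2-yl)methyl]-3-(pivaloyloxy)cyclohexa-2,4-dien-1-one | O=C1C=C(OC(=O)C(C)(C)C)C=C(CC2(CCCCC)OCCO2)C1Oc1cc(OC)cc2cc(CCCCC)oc(=O)c12 | intermediate
24 | 3-hydroxy-4-[(6-methoxy-1-oxo-3-pentyl-1H-isochromen-8-yl)oxy]-5-[(2-pentyl-1,3-dioxolan-2-yl)methyl]phenyl pivalate | CCCCCC1(Cc2cc(OC(=O)C(C)(C)C)cc(O)c2Oc2cc(OC)cc3cc(CCCCC)oc(=O)c23)OCCO1 | intermediate
25 | 8-{2,4-dihydroxy-6-[(2-pentyl-1,3-dioxolan-2-yl)methyl]phenoxy}-6-methoxy-3-pentyl-1H-isochromen-1-one | CCCCCC1(Cc2cc(O)cc(O)c2Oc2cc(OC)cc3cc(CCCCC)oc(=O)c23)OCCO1 | intermediate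
26 | 2,4-dihydroxy-5-[(6-methoxy-1-oxo-3-pentyl-1H-isochromen-8-yl)oxy]-6-[(2-pentyl-1,3-dioxolan-2-yl)methyl]benzoic acid | CCCCCC1(Cc2c(Oc3cc(OC)cc4cc(CCCCC)oc(=O)c34)c(O)cc(O)c2C(=O)O)OCCO1 | intermediate
27 | β-collatolic acid, 2,4-dihydroxy-5-[(6-methoxy-1-oxo-3-pentyl-1H-isochromen-8-yl)oxy]-6-(2-oxoheptyl)benzoic acid | CCCCCC(=O)Cc1c(Oc2cc(OC)cc3cc(CCCCC)oc(=O)c23)c(O)cc(O)c1C(=O)O | target

Total step count: 17. Longest linear sequence: 12 steps (steps 1–6, then 12–17). The isocoumarin branch (steps 7–11) joins at step 12.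

Steps most likely to fail

Step 14. The pivalate sits on a carbon that is both propargylic and allylic to an enol ether. Heterolysis of the C1–O bond assisted by the aryloxy oxygen, or a [3,3] shift of the ester towards C5, may therefore outrun the rhodium-triggered 1,2-shift. Five-membered closure of the vinylcarbene may also compete with CO uptake. The fallback gives up building ring A around the ether and makes the diaryl ether by copper catalysis. It sets out from phenol 16 (with acid chloride 11 as the second numbered input) and comes back at resorcinol 25.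
- Commercial 3,5-bis(benzyloxy)benzyl bromide is treated with zinc dust and LiCl in THF to give [3,5-bis(benzyloxy)benzyl]zinc bromide F1.
- Negishi acylation of F1 with 11 under Pd(PPh3)4 catalysis gives 1-[3,5-bis(benzyloxy)phenyl]heptan-2-one F2.
- Ketalisation as in step 2 gives 2-[3,5-bis(benzyloxy)benzyl]-2-pentyl-1,3-dioxolane F3.
- Iodination with N-iodosuccinimide in MeCN should go next to the side chain and para to a benzyloxy group (the two such positions are equivalent), giving 2-[3,5-bis(benzyloxy)-2-iodobenzyl]-2-pentyl-1,3-dioxolane F4.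
- Ullmann-type coupling with 16 (CuI, picolinic acid, K3PO4, DMSO, 90 °C) gives 8-{2,4-bis(benzyloxy)-6-[(2-pentyl-1,3-dioxolan-2-yl)methyl]phenoxy}-6-methoxy-3-pentyl-1H-isochromen-1-one F5.
- Hydrogenolysis (H2, Pd/C, EtOAc, stopped after two equivalents) gives 25.

Step 16. Carboxylation may go to C3 between the two hydroxyls, or may reverse at the temperature needed. The basic magnesium methoxide medium may also open the lactone, or let the C4 phenoxide add to the lactone carbonyl and set up an equilibrium with the seven-membered depsidone isomer. The fallback installs the carbon electrophilically at the aldehyde level. It sets out from 25 and comes back at 26.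
- Vilsmeier–Haack formylation (POCl3, DMF, 0 °C → rt, then aq. NaOAc) attacks 5-alkylresorcinols para to one hydroxyl and next to the alkyl chain. It should give 2,4-dihydroxy-5-[(6-methoxy-1-oxo-3-pentyl-1H-isochromen-8-yl)oxy]-6-[(2-pentyl-1,3-dioxolan-2-yl)methyl]benzaldehyde F6.
- Pinnick oxidation (NaClO2, NaH2PO4, DMSO as hypochlorite scavenger, aq. t-BuOH, rt) gives 26.

Step 13. The magnesium acetylide may attack the lactone carbonyl, or attack the β-carbon with loss of the aryloxide. Acylation of the hindered magnesium alkoxide may also be too slow, which exposes the free alcohol to ionisation on work-up. The fallback uses an aldehyde-selective, non-basic organochromium reagent and a silyl-capped alkyne. It sets out from 17 and comes back at 20.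
- 1-Iodo-2-(trimethylsilyl)acetylene with CrCl2 (excess) and NiCl2 (cat.) in DMF at rt (Nozaki–Hiyama–Kishi-type alkynylation) gives racemic (E)-1-[(6-methoxy-1-oxo-3-pentyl-1H-isochromen-8-yl)oxy]-2-[(2-pentyl-1,3-dioxolan-2-yl)methyl]-5-(trimethylsilyl)pent-1-en-4-yn-3-ol F7.
- PivCl, Et3N and DMAP in CH2Cl2 give its pivalate F8.
- Buffered desilylation (TBAF, AcOH, THF, 0 °C) gives 20.

Further compounds
F1 | step 14 | [3,5-bis(benzyloxy)benzyl]zinc bromide | Br[Zn]Cc1cc(OCc2ccccc2)cc(OCc2ccccc2)c1
F2 | step 14 | 1-[3,5-bis(benzyloxy)phenyl]heptan-2-one | CCCCCC(=O)Cc1cc(OCc2ccccc2)cc(OCc2ccccc2)c1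
F3 | step 14 | 2-[3,5-bis(benzyloxy)benzyl]-2-pentyl-1,3-dioxolane | CCCCCC1(Cc2cc(OCc3ccccc3)cc(OCc3ccccc3)c2)OCCO1
F4 | step 14 | 2-[3,5-bis(benzyloxy)-2-iodobenzyl]-2-pentyl-1,3-dioxolane | CCCCCC1(Cc2cc(OCc3ccccc3)cc(OCc3ccccc3)c2I)OCCO1
F5 | step 14 | 8-{2,4-bis(benzyloxy)-6-[(2-pentyl-1,3-dioxolan-2-yl)methyl]phenoxy}-6-methoxy-3-pentyl-1H-isochromen-1-one | CCCCCC1(Cc2cc(OCc3ccccc3)cc(OCc3ccccc3)c2Oc2cc(OC)cc3cc(CCCCC)oc(=O)c23)OCCO1
F6 | step 16 | 2,4-dihydroxy-5-[(6-methoxy-1-oxo-3-pentyl-1H-isochromen-8-yl)oxy]-6-[(2-pentyl-1,3-dioxolan-2-yl)methyl]benzaldehyde | CCCCCC1(Cc2c(Oc3cc(OC)cc4cc(CCCCC)oc(=O)c34)c(O)cc(O)c2C=O)OCCO1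
F7 | step 13 | racemic (E)-1-[(6-methoxy-1-oxo-3-pentyl-1H-isochromen-8-yl)oxy]-2-[(2-pentyl-1,3-dioxolan-2-yl)methyl]-5-(trimethylsilyl)pent-1-en-4-yn-3-ol | C[Si](C)(C)C#CC(O)/C(CC1(CCCCC)OCCO1)=C/Oc1cc(OC)cc2cc(CCCCC)oc(=O)c12
F8 | step 13 | racemic (E)-1-[(6-methoxy-1-oxo-3-pentyl-1H-isochromen-8-yl)oxy]-2-[(2-pentyl-1,3-dioxolan-2-yl)methyl]-5-(trimethylsilyl)pent-1-en-4-yn-3-yl pivalate | C[Si](C)(C)C#CC(OC(=O)C(C)(C)C)/C(CC1(CCCCC)OCCO1)=C/Oc1cc(OC)cc2cc(CCCCC)oc(=O)c12
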